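**Plan** (halimane numbering: decalin C1–C10, side chain C11–C16, C17 on C8, C18/C19 on C4, C20 on C9)
- Retrosynthesis: the glyceryl ester is cut first. The C1=C10 alkene is traced to a C1 ketone; ring A is then cut at C2–C3 (aldol condensation of a C1 methyl ketone with a C3 aldehyde) and ring B at C5–C10 (Claisen, after adding C6=C7). Both cuts lead to one 2-alkenyl-6-methyl-3,4-dihydro-2H-pyran, 17.
- Enabling feature: C1 lies γ,δ to C6=C7 of ring B and 1,5 to C3, both across the C5–C10 bond, and C4 is quaternary. The C1 oxygen can therefore be tied to C7 in a ring O–C7–C8–C9–C10–C1, whose [3,3] shift makes ring B and frees the ketone that closes ring A.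
- Forward: enal 2 and a propionyl oxazolidinone give the C7/C8 aldol; a citronellol-derived Grignard reagent adds C11–C15; lactonization and conjugate methylation build the oxacycle with quaternary C9; the cascade then forms ring B, then ring A.
- Stereochemistry: C13 from (R)-citronellol; C7 and C8 from the (R)-benzyl auxiliary; C9 by cuprate addition anti to the C8 methyl; C5 by transfer from C7 (then lost as a stereocenter) through the boat Claisen transition state of the E-alkene.
- End game: α′-enol triflate, diimide and formate reduction place the C1=C10 alkene; desilylation, oxidation, esterification with 1,3-O-benzylideneglycerol and acetal removal finish.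

Key step: step 13

Remark: C10 of 18–20 is formed with the acyl group cis to C4 and may epimerize under the basic conditions; this has no consequence because C10 becomes sp2 in step 14 (SMILES show the first-formed isomer).

Step 1
Reactants: 1 methyl 2,2-dimethyl-3-oxopropanoate
Product: 2 methyl (3E)-2,2-dimethyl-5-oxopent-3-enoate
Conditions: Ph3P=CHCHO, toluene, 80 °C
Reagents that add atoms: (triphenylphosphoranylidene)acetaldehyde, O=CC=P(c1ccccc1)(c1ccccc1)c1ccccc1
Why: Wittig olefination of the non-enolizable, ester-activated aldehyde with the stabilized formyl ylide should give the E-enal (C5=C6, C7 aldehyde), and the conjugated product is less electrophilic than 1, which should limit a second homologation.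

Step 2
Reactants: 2 methyl (3E)-2,2-dimethyl-5-oxopent-3-enoate; 3 (4R)-4-benzyl-3-propanoyl-1,3-oxazolidin-2-one
Product: 5 methyl (3E,5S,6R)-7-[(4R)-4-benzyl-2-oxo-1,3-oxazolidin-3-yl]-5-hydroxy-2,2,6-trimethyl-7-oxohept-3-enoate, via boron enolate 4 (not isolated)
Conditions: 3, Bu2BOTf, iPr2NEt, CH2Cl2, 0 °C; then 2, −78 → 0 °C; H2O2, MeOH, pH 7 buffer
Reagents that add atoms: none
Why: Evans syn-aldol: the Z-boron enolate 4 reacts through a closed chair transition state in which the (R)-benzyl auxiliary shields one enolate face, so C7 (S) and C8 (R) are set together with syn relative configuration, and the enal reacts only at its carbonyl carbon.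

Step 3
Reactants: 5 aldol adduct
Product: 6 methyl (3E,5S,6R)-5-hydroxy-7-[methoxy(methyl)amino]-2,2,6-trimethyl-7-oxohept-3-enoate
Conditions: MeNH(OMe)·HCl, AlMe3, CH2Cl2, −10 → 0 °C
Reagents that add atoms: N,O-dimethylhydroxylamine hydrochloride, CNOC.Cl
Why: Aluminium-amide transamination of the imide, assisted by chelation to the free C7 hydroxyl, should release the auxiliary and give the Weinreb amide, while the neopentyl methyl ester is too hindered to react.

Step 4
Reactants: 7 (R)-citronellol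
Product: 8 tert-butyl{[(3R)-3,7-dimethyloct-6-en-1-yl]oxy}diphenylsilane
Conditions: t-BuPh2SiCl, imidazole, CH2Cl2, 23 °C
Reagents that add atoms: tert-butyl(chloro)diphenylsilane, CC(C)(C)[Si](Cl)(c1ccccc1)c1ccccc1
Why: Standard silylation of the primary alcohol gives an ether that should survive all organometallic, basic and thermal steps up to step 17; the C13 stereocenter comes unchanged from the chiral pool.

Step 5
Reactants: 8 silyl ether of citronellol
Product: 9 (4R)-6-[(tert-butyldiphenylsilyl)oxy]-4-methylhexanoic acid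
Conditions: KMnO4 (cat.), NaIO4, t-BuOH/H2O, pH 7, 23 °C
Reagents that add atoms: sodium periodate, [Na+].[O-]I(=O)(=O)=O; water, O
Why: Permanganate–periodate oxidative cleavage of the trisubstituted alkene should give the carboxylic acid and acetone without touching the aryl silyl ether.

Step 6
Reactants: 9 carboxylic acid
Product: 10 tert-butyl{[(3S)-5-iodo-3-methylpentyl]oxy}diphenylsilane
Conditions: PhI(OAc)2, I2, cyclohexane, hν, 80 °C
Reagents that add atoms: iodine, II
Why: Hunsdiecker-type iododecarboxylation through the acyl hypoiodite and a primary alkyl radical should shorten the chain by one carbon to the C11 iodide; the remote stereocenter is not involved (the descriptor changes only because iodine outranks oxygen).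

Step 7
Reactants: 10 iodide; 6 Weinreb amide
Product: 12 methyl (3E,5S,6R,10R)-12-[(tert-butyldiphenylsilyl)oxy]-5-hydroxy-2,2,6,10-tetramethyl-7-oxododec-3-enoate, via Grignard reagent 11 (not isolated)
Conditions: 10, Mg, Et2O, 23 °C; separately 6, iPrMgCl, THF, −20 °C; then 11, 0 °C; aq. NH4Cl
Reagents that add atoms: none
Why: Weinreb ketone synthesis: after the C7 hydroxyl is masked as its magnesium alkoxide, the Grignard reagent adds once to the amide through the chelated tetrahedral intermediate and forms the C9–C11 bond, while the hindered ester should stay intact.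

Step 8
Reactants: 12 β-hydroxy ketone
Product: 13 methyl (3E)-4-[(2S,3S)-4-{(3R)-5-[(tert-butyldiphenylsilyl)oxy]-3-methylpentyl}-3-methyl-6-oxo-3,6-dihydro-2H-pyran-2-yl]-2,2-dimethylbut-3-enoate
Conditions: Ph3P=C=C=O, toluene, 110 °C
Reagents that add atoms: (triphenylphosphoranylidene)ketene, O=C=C=P(c1ccccc1)(c1ccccc1)c1ccccc1
Why: Addition of the C7 hydroxyl to the cumulated ylide gives an ester-stabilized ylide that should close by intramolecular Wittig reaction on the C9 ketone to the α,β-unsaturated δ-lactone (C1 and C10 added, C9=C10 in the ring).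

Step 9
Reactants: 13 unsaturated lactone
Product: 14 methyl (3E)-4-[(2S,3S,4S)-4-{(3R)-5-[(tert-butyldiphenylsilyl)oxy]-3-methylpentyl}-3,4-dimethyl-6-oxooxan-2-yl]-2,2-dimethylbut-3-enoate
Conditions: Me2CuLi (from MeLi and CuI), Et2O, −40 → 0 °C; aq. NH4Cl
Reagents that add atoms: lithium dimethylcuprate, [Li+].C[Cu-]C
Why: Organocuprate conjugate addition: in the lactone half-chair the C8 methyl sits pseudo-axial (away from the C9 substituent) and the alkenyl group pseudo-equatorial, so axial delivery of methyl to C9 from the face opposite the C8 methyl should set the quaternary center with C20 trans to C17 and the C11 chain cis to the C7 alkenyl group.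

Step 10
Reactants: 14 lactone
Product: 15 methyl (3E)-4-[(2S,3S,4R)-4-{(3R)-5-[(tert-butyldiphenylsilyl)oxy]-3-methylpentyl}-6-[(diphenoxyphosphoryl)oxy]-3,4-dimethyl-3,4-dihydro-2H-pyran-2-yl]-2,2-dimethylbut-3-enoate
Conditions: KN(SiMe3)2, (PhO)2P(O)Cl, THF/HMPA, −78 °C
Reagents that add atoms: diphenyl chlorophosphate, O=P(Cl)(Oc1ccccc1)Oc1ccccc1
Why: O-phosphorylation of the lactone enolate (the C10 hydrogens are the only acidic ones, since the other ester has no α-hydrogen) should give the cyclic ketene acetal phosphate at −78 °C, where no sigmatropic shift occurs.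

Step 11
Reactants: 15 ketene acetal phosphate
Product: 16 methyl (3E)-4-[(2S,3S,4R)-4-{(3R)-5-[(tert-butyldiphenylsilyl)oxy]-3-methylpentyl}-3,4,6-trimethyl-3,4-dihydro-2H-pyran-2-yl]-2,2-dimethylbut-3-enoate
Conditions: MeZnCl, Pd(PPh3)4 (cat.), THF, 50 °C
Reagents that add atoms: methylzinc chloride, C[Zn]Cl
Why: Negishi cross-coupling of the ketene acetal phosphate (oxidative addition of zerovalent palladium into the C–O bond, methyl transfer from zinc, reductive elimination) should install C2 and leave the enol ether double bond fixed in the ring at C10=C1, as the key step requires.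

Step 12
Reactants: 16 dihydropyran ester
Product: 17 (3E)-4-[(2S,3S,4R)-4-{(3R)-5-[(tert-butyldiphenylsilyl)oxy]-3-methylpentyl}-3,4,6-trimethyl-3,4-dihydro-2H-pyran-2-yl]-2,2-dimethylbut-3-enal
Conditions: iBu2AlH (1.1 equiv), CH2Cl2, −78 °C; aq. potassium sodium tartrate
Reagents that add atoms: none
Why: Partial reduction of the α-quaternary methyl ester should stop at the aldehyde because the hindered tetrahedral aluminate is stable at −78 °C; the enol ether, alkene and silyl ether are inert and the work-up is non-acidic.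

Step 13
Reactants: 17 dihydropyran aldehyde
Product: 20 (4aR,7R,8R,8aR)-8-{(3R)-5-[(tert-butyldiphenylsilyl)oxy]-3-methylpentyl}-4,4,7,8-tetramethyl-4a,7,8,8a-tetrahydronaphthalen-1(4H)-one, via keto aldehyde 18 (not isolated), via aldol 19 (not isolated)
Conditions: DBU (0.5 equiv), BHT (cat.), degassed toluene, sealed tube, 200 °C
Reagents that add atoms: none
Why: Heating should trigger a thermal [3,3]-sigmatropic (Claisen) shift of the cyclic allyl vinyl ether C10=C1–O–C7–C6=C5, which the dihydropyran ring forces through a boat, bicyclo[2.2.2]-like transition state; it forms C5–C10, cuts O–C7 and converts the oxacycle into carbocyclic ring B (C6=C7) bearing a C1 methyl ketone (18). The closest known reaction type is the Claisen rearrangement of 2-alkenyl-3,4-dihydro-2H-pyrans to 4-acylcyclohexenes, followed by the aldol cyclodehydration of a 1,5-keto aldehyde as in a Robinson annulation. With DBU, the C2 methyl enolate of 18 adds to the non-enolizable C3 aldehyde in a 6-(enolendo)-exo-trig closure (19), and loss of water gives the ring A enone 20 with the new C2–C3 bond. C5 is the only lasting new stereocenter: the alkenyl arm can reach C10 only on the ring face fixed by C7, and the E-alkene turns H5 toward the C8–C9 bridge, so the all-cis array of 17 (C7 alkenyl, C8 methyl, C9 side chain) should give H5 cis to C11 and C17 as in the target, while C10 (acetyl cis to C4) becomes sp2 later. The step needs the endocyclic enol ether (an exocyclic isomer would lead to a cyclooctenone), secured by step 11, and the right aldol regiochemistry, secured because the C10 enolate could only close a four-membered ring and C4 is quaternary.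

Step 14
Reactants: 20 dienone
Product: 21 (4aS,7R,8R)-8-{(3R)-5-[(tert-butyldiphenylsilyl)oxy]-3-methylpentyl}-4,4,7,8-tetramethyl-4,4a,7,8-tetrahydronaphthalen-1-yl trifluoromethanesulfonate
Conditions: KN(SiMe3)2, THF, −78 °C; then PhNTf2, −78 → 0 °C
Reagents that add atoms: N-phenylbis(trifluoromethanesulfonimide), O=S(=O)(N(c1ccccc1)S(=O)(=O)C(F)(F)F)C(F)(F)F
Why: Regiospecific enolization: C10–H is the only acidic position of 20 (C2 is vinylic and C4 quaternary, so there is no γ-hydrogen), and O-triflation of the cross-conjugated dienolate should fix the C1=C10 double bond as a 2-triflyloxy-1,3-diene.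

Step 15
Reactants: 21 dienyl triflate
Product: 22 (4aS,7R,8R)-8-{(3R)-5-[(tert-butyldiphenylsilyl)oxy]-3-methylpentyl}-4,4,7,8-tetramethyl-2,3,4,4a,5,6,7,8-octahydronaphthalen-1-yl trifluoromethanesulfonate
Conditions: 2-nitrobenzenesulfonohydrazide (excess), Et3N, CH2Cl2, 23 °C
Reagents that add atoms: none
Why: Diimide reduction transfers H2 in a concerted syn fashion to the two cis-disubstituted alkenes (C2=C3 and C6=C7), whereas the tetrasubstituted, electron-poor enol triflate double bond should not react.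

Step 16
Reactants: 22 enol triflate
Product: 23 tert-butyl({(3R)-3-methyl-5-[(1R,2R,4aS)-1,2,5,5-tetramethyl-1,2,3,4,4a,5,6,7-octahydronaphthalen-1-yl]pentyl}oxy)diphenylsilane
Conditions: Pd(OAc)2 (cat.), PPh3 (cat.), HCO2H, Bu3N, DMF, 60 °C
Reagents that add atoms: none
Why: Palladium-catalysed formate reduction of the vinyl triflate (oxidative addition, formate-to-hydride exchange with loss of CO2, reductive elimination) replaces the triflate by hydrogen without moving the double bond, giving the trisubstituted C1=C10 alkene.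

Step 17
Reactants: 23 silyl ether
Product: 24 (3R)-3-methyl-5-[(1R,2R,4aS)-1,2,5,5-tetramethyl-1,2,3,4,4a,5,6,7-octahydronaphthalen-1-yl]pentan-1-ol
Conditions: Bu4NF, THF, 23 °C
Reagents that add atoms: none
Why: Fluoride-mediated desilylation frees the C15 alcohol under conditions that cannot isomerize the alkene.

Step 18
Reactants: 24 alcohol
Product: 25 (3R)-3-methyl-5-[(1R,2R,4aS)-1,2,5,5-tetramethyl-1,2,3,4,4a,5,6,7-octahydronaphthalen-1-yl]pentanoic acid
Conditions: TEMPO (cat.), PhI(OAc)2, MeCN/H2O, 23 °C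
Reagents that add atoms: water, O
Why: Oxoammonium (TEMPO) oxidation of the primary alcohol through the aldehyde hydrate should give the acid, and the hindered trisubstituted alkene is not attacked by this oxidant.

Step 19
Reactants: 25 acid; 26 cis-2-phenyl-1,3-dioxan-5-ol
Product: 27 cis-2-phenyl-1,3-dioxan-5-yl (3R)-3-methyl-5-[(1R,2R,4aS)-1,2,5,5-tetramethyl-1,2,3,4,4a,5,6,7-octahydronaphthalen-1-yl]pentanoate
Conditions: EDC·HCl, DMAP (cat.), CH2Cl2, 23 °C
Reagents that add atoms: none
Why: Steglich esterification acylates the only free hydroxyl of 1,3-O-benzylideneglycerol, which places the acyl group on the central glycerol oxygen.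

Step 20
Reactants: 27 benzylidene-protected ester
Product: 28 1,3-dihydroxypropan-2-yl (3R)-3-methyl-5-[(1R,2R,4aS)-1,2,5,5-tetramethyl-1,2,3,4,4a,5,6,7-octahydronaphthalen-1-yl]pentanoate
Conditions: B(OH)3, B(OMe)3, reflux; then H2O
Reagents that add atoms: none
Why: Boric acid transacetalization removes the benzylidene group as benzaldehyde through a cyclic borate that water then hydrolyses, a mild method that should avoid both 2→1 acyl shift and acid-induced migration of the C1=C10 alkene.

**Compound list**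
1 | methyl 2,2-dimethyl-3-oxopropanoate | COC(=O)C(C)(C)C=O | starting material
2 | methyl (3E)-2,2-dimethyl-5-oxopent-3-enoate | COC(=O)C(C)(C)/C=C/C=O | intermediate
3 | (4R)-4-benzyl-3-propanoyl-1,3-oxazolidin-2-one | CCC(=O)N1C(=O)OC[C@H]1Cc1ccccc1 | starting material
4 | dibutylboron Z-enolate of 3 | C/C=C(\OB(CCCC)CCCC)N1C(=O)OC[C@H]1Cc1ccccc1 | intermediate
5 | methyl (3E,5S,6R)-7-[(4R)-4-benzyl-2-oxo-1,3-oxazolidin-3-yl]-5-hydroxy-2,2,6-trimethyl-7-oxohept-3-enoate | COC(=O)C(C)(C)/C=C/[C@H](O)[C@@H](C)C(=O)N1C(=O)OC[C@H]1Cc1ccccc1 | intermediate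
6 | methyl (3E,5S,6R)-5-hydroxy-7-[methoxy(methyl)amino]-2,2,6-trimethyl-7-oxohept-3-enoate | COC(=O)C(C)(C)/C=C/[C@H](O)[C@@H](C)C(=O)N(C)OC | intermediate
7 | (R)-citronellol, (3R)-3,7-dimethyloct-6-en-1-ol | C[C@H](CCC=C(C)C)CCO | starting material
8 | tert-butyl{[(3R)-3,7-dimethyloct-6-en-1-yl]oxy}diphenylsilane | C[C@H](CCC=C(C)C)CCO[Si](c1ccccc1)(c1ccccc1)C(C)(C)C | intermediate
9 | (4R)-6-[(tert-butyldiphenylsilyl)oxy]-4-methylhexanoic acid | C[C@H](CCC(=O)O)CCO[Si](c1ccccc1)(c1ccccc1)C(C)(C)C | intermediate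
10 | tert-butyl{[(3S)-5-iodo-3-methylpentyl]oxy}diphenylsilane | C[C@H](CCI)CCO[Si](c1ccccc1)(c1ccccc1)C(C)(C)C | intermediate
11 | {(3S)-5-[(tert-butyldiphenylsilyl)oxy]-3-methylpentyl}magnesium iodide | C[C@H](CC[Mg]I)CCO[Si](c1ccccc1)(c1ccccc1)C(C)(C)C | intermediate
12 | methyl (3E,5S,6R,10R)-12-[(tert-butyldiphenylsilyl)oxy]-5-hydroxy-2,2,6,10-tetramethyl-7-oxododec-3-enoate | COC(=O)C(C)(C)/C=C/[C@H](O)[C@@H](C)C(=O)CC[C@@H](C)CCO[Si](c1ccccc1)(c1ccccc1)C(C)(C)C | intermediate
13 | methyl (3E)-4-[(2S,3S)-4-{(3R)-5-[(tert-butyldiphenylsilyl)oxy]-3-methylpentyl}-3-methyl-6-oxo-3,6-dihydro-2H-pyran-2-yl]-2,2-dimethylbut-3-enoate | COC(=O)C(C)(C)/C=C/[C@@H]1OC(=O)C=C(CC[C@@H](C)CCO[Si](c2ccccc2)(c2ccccc2)C(C)(C)C)[C@@H]1C | intermediate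
14 | methyl (3E)-4-[(2S,3S,4S)-4-{(3R)-5-[(tert-butyldiphenylsilyl)oxy]-3-methylpentyl}-3,4-dimethyl-6-oxooxan-2-yl]-2,2-dimethylbut-3-enoate | COC(=O)C(C)(C)/C=C/[C@@H]1OC(=O)C[C@](C)(CC[C@@H](C)CCO[Si](c2ccccc2)(c2ccccc2)C(C)(C)C)[C@@H]1C | intermediate
15 | methyl (3E)-4-[(2S,3S,4R)-4-{(3R)-5-[(tert-butyldiphenylsilyl)oxy]-3-methylpentyl}-6-[(diphenoxyphosphoryl)oxy]-3,4-dimethyl-3,4-dihydro-2H-pyran-2-yl]-2,2-dimethylbut-3-enoate | COC(=O)C(C)(C)/C=C/[C@@H]1OC(OP(=O)(Oc2ccccc2)Oc2ccccc2)=C[C@](C)(CC[C@@H](C)CCO[Si](c2ccccc2)(c2ccccc2)C(C)(C)C)[C@@H]1C | intermediate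
16 | methyl (3E)-4-[(2S,3S,4R)-4-{(3R)-5-[(tert-butyldiphenylsilyl)oxy]-3-methylpentyl}-3,4,6-trimethyl-3,4-dihydro-2H-pyran-2-yl]-2,2-dimethylbut-3-enoate | COC(=O)C(C)(C)/C=C/[C@@H]1OC(C)=C[C@](C)(CC[C@@H](C)CCO[Si](c2ccccc2)(c2ccccc2)C(C)(C)C)[C@@H]1C | intermediate
17 | (3E)-4-[(2S,3S,4R)-4-{(3R)-5-[(tert-butyldiphenylsilyl)oxy]-3-methylpentyl}-3,4,6-trimethyl-3,4-dihydro-2H-pyran-2-yl]-2,2-dimethylbut-3-enal | O=CC(C)(C)/C=C/[C@@H]1OC(C)=C[C@](C)(CC[C@@H](C)CCO[Si](c2ccccc2)(c2ccccc2)C(C)(C)C)[C@@H]1C | intermediate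
18 | 2-[(1R,4R,5R,6R)-6-acetyl-5-{(3R)-5-[(tert-butyldiphenylsilyl)oxy]-3-methylpentyl}-4,5-dimethylcyclohex-2-en-1-yl]-2-methylpropanal | CC(=O)[C@@H]1[C@H](C(C)(C)C=O)C=C[C@@H](C)[C@@]1(C)CC[C@@H](C)CCO[Si](c1ccccc1)(c1ccccc1)C(C)(C)C | intermediate
19 | (4aR,7R,8R,8aR)-8-{(3R)-5-[(tert-butyldiphenylsilyl)oxy]-3-methylpentyl}-3-hydroxy-4,4,7,8-tetramethyl-3,4,4a,7,8,8a-hexahydronaphthalen-1(2H)-one (C3 epimers) | O=C1CC(O)C(C)(C)[C@@H]2C=C[C@@H](C)[C@@](C)(CC[C@@H](C)CCO[Si](c3ccccc3)(c3ccccc3)C(C)(C)C)[C@H]12 | intermediate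
20 | (4aR,7R,8R,8aR)-8-{(3R)-5-[(tert-butyldiphenylsilyl)oxy]-3-methylpentyl}-4,4,7,8-tetramethyl-4a,7,8,8a-tetrahydronaphthalen-1(4H)-one | O=C1C=CC(C)(C)[C@@H]2C=C[C@@H](C)[C@@](C)(CC[C@@H](C)CCO[Si](c3ccccc3)(c3ccccc3)C(C)(C)C)[C@H]12 | intermediate
21 | (4aS,7R,8R)-8-{(3R)-5-[(tert-butyldiphenylsilyl)oxy]-3-methylpentyl}-4,4,7,8-tetramethyl-4,4a,7,8-tetrahydronaphthalen-1-yl trifluoromethanesulfonate | CC1(C)C=CC(OS(=O)(=O)C(F)(F)F)=C2[C@H]1C=C[C@@H](C)[C@@]2(C)CC[C@@H](C)CCO[Si](c1ccccc1)(c1ccccc1)C(C)(C)C | intermediate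
22 | (4aS,7R,8R)-8-{(3R)-5-[(tert-butyldiphenylsilyl)oxy]-3-methylpentyl}-4,4,7,8-tetramethyl-2,3,4,4a,5,6,7,8-octahydronaphthalen-1-yl trifluoromethanesulfonate | CC1(C)CCC(OS(=O)(=O)C(F)(F)F)=C2[C@H]1CC[C@@H](C)[C@@]2(C)CC[C@@H](C)CCO[Si](c1ccccc1)(c1ccccc1)C(C)(C)C | intermediate
23 | tert-butyl({(3R)-3-methyl-5-[(1R,2R,4aS)-1,2,5,5-tetramethyl-1,2,3,4,4a,5,6,7-octahydronaphthalen-1-yl]pentyl}oxy)diphenylsilane | CC1(C)CCC=C2[C@H]1CC[C@@H](C)[C@@]2(C)CC[C@@H](C)CCO[Si](c1ccccc1)(c1ccccc1)C(C)(C)C | intermediate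
24 | (3R)-3-methyl-5-[(1R,2R,4aS)-1,2,5,5-tetramethyl-1,2,3,4,4a,5,6,7-octahydronaphthalen-1-yl]pentan-1-ol | CC1(C)CCC=C2[C@H]1CC[C@@H](C)[C@@]2(C)CC[C@@H](C)CCO | intermediate
25 | (3R)-3-methyl-5-[(1R,2R,4aS)-1,2,5,5-tetramethyl-1,2,3,4,4a,5,6,7-octahydronaphthalen-1-yl]pentanoic acid | CC1(C)CCC=C2[C@H]1CC[C@@H](C)[C@@]2(C)CC[C@@H](C)CC(=O)O | intermediate
26 | cis-2-phenyl-1,3-dioxan-5-ol (1,3-O-benzylideneglycerol) | O[C@H]1CO[C@@H](c2ccccc2)OC1 | starting material
27 | cis-2-phenyl-1,3-dioxan-5-yl (3R)-3-methyl-5-[(1R,2R,4aS)-1,2,5,5-tetramethyl-1,2,3,4,4a,5,6,7-octahydronaphthalen-1-yl]pentanoate | CC1(C)CCC=C2[C@H]1CC[C@@H](C)[C@@]2(C)CC[C@@H](C)CC(=O)O[C@H]1CO[C@@H](c2ccccc2)OC1 | intermediate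
28 | 1,3-dihydroxypropan-2-yl (3R)-3-methyl-5-[(1R,2R,4aS)-1,2,5,5-tetramethyl-1,2,3,4,4a,5,6,7-octahydronaphthalen-1-yl]pentanoate | C[C@H](CC[C@@]1(C)C2=CCCC(C)(C)[C@@H]2CC[C@H]1C)CC(=O)OC(CO)CO | target

**Step count and risks**
Total: 20 steps. Longest linear sequence: 17 steps (steps 1–3 and 7–20, or steps 4–20).

Most likely to fail:

Step 13. The [3,3] shift must join two neopentyl-type carbons (C5 beside quaternary C4, C10 beside quaternary C9) and may need temperatures at which decarbonylation of the β,γ-unsaturated aldehyde or fragmentation of the dihydropyran competes; the base-mediated ring closure may also lag behind. Fallback, setting out from 14 and returning at 18: the two bond formations are separated and the sigmatropic step is run on the more reactive silyl ketene acetal. Lactone 14 is treated with KN(SiMe3)2 and tBuMe2SiCl (THF/HMPA, −78 °C), warmed in toluene to 100 °C (Ireland–Claisen ring contraction through the same boat transition state) and hydrolysed to the cyclohexenecarboxylic acid F1. Coupling with MeNH(OMe)·HCl (EDC·HCl) gives the Weinreb amide F2, MeMgBr gives the methyl ketone F3 (the neopentyl ester survives), LiAlH4 gives the diol F4, and Swern oxidation gives keto aldehyde 18, which KOH in MeOH closes to 20.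

Step 14. Deprotonation at C10–H, flanked by quaternary C9, may be slow or incomplete, and allylic strain in the tetrasubstituted enol triflate may disfavor its formation, so that the enone is recovered or degraded. Fallback, setting out from 20 and returning at 23: hydrogenation (H2, Pd/C, EtOAc) saturates C2=C3 and C6=C7 to the decalone F5, NaBH4 gives the C1 alcohol F6, and E2 dehydration with POCl3 in pyridine toward the tertiary C10–H (Zaitsev) gives 23 directly, which bypasses steps 14–16.

Step 9. Conjugate addition to the β,β-disubstituted lactone may be sluggish, with competing 1,2-addition, and facial selectivity could erode if the alternative half-chair reacts. Fallback, setting out from 12 and returning at 14: the acceptor is doubly activated. Esterification of 12 with allyl hydrogen malonate (EDC·HCl, DMAP) gives the malonate ester F7; intramolecular Knoevenagel condensation (piperidine, AcOH, benzene, reflux) gives the α-allyloxycarbonyl unsaturated lactone F8; MeMgBr with catalytic CuI adds methyl anti to the C8 methyl to give F9; deallylation with Pd(PPh3)4 and HCO2H/Et3N followed by thermal decarboxylation gives 14.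

**Further compounds**
F1 | step 13 | carboxylic acid analogue of 18 (CO2H on C10, CO2Me in place of CHO), same ring configuration as 18 | OC(=O)[C@@H]1[C@H](C(C)(C)C(=O)OC)C=C[C@@H](C)[C@@]1(C)CC[C@@H](C)CCO[Si](c1ccccc1)(c1ccccc1)C(C)(C)C
F2 | step 13 | N-methoxy-N-methylamide of F1 | CON(C)C(=O)[C@@H]1[C@H](C(C)(C)C(=O)OC)C=C[C@@H](C)[C@@]1(C)CC[C@@H](C)CCO[Si](c1ccccc1)(c1ccccc1)C(C)(C)C
F3 | step 13 | methyl ketone ester (acetyl on C10, CO2Me on C4) | CC(=O)[C@@H]1[C@H](C(C)(C)C(=O)OC)C=C[C@@H](C)[C@@]1(C)CC[C@@H](C)CCO[Si](c1ccccc1)(c1ccccc1)C(C)(C)C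
F4 | step 13 | diol (C1 secondary alcohol, C3 primary alcohol; C1 epimers) | CC(O)[C@@H]1[C@H](C(C)(C)CO)C=C[C@@H](C)[C@@]1(C)CC[C@@H](C)CCO[Si](c1ccccc1)(c1ccccc1)C(C)(C)C
F5 | step 14 | saturated decalone (C1 ketone, no alkenes) | O=C1CCC(C)(C)[C@@H]2CC[C@@H](C)[C@@](C)(CC[C@@H](C)CCO[Si](c3ccccc3)(c3ccccc3)C(C)(C)C)[C@H]12
F6 | step 14 | saturated C1 alcohol (C1 epimers) | OC1CCC(C)(C)[C@@H]2CC[C@@H](C)[C@@](C)(CC[C@@H](C)CCO[Si](c3ccccc3)(c3ccccc3)C(C)(C)C)[C@H]12
F7 | step 9 | allyl malonate ester of the C7 hydroxyl of 12 | COC(=O)C(C)(C)/C=C/[C@H](OC(=O)CC(=O)OCC=C)[C@@H](C)C(=O)CC[C@@H](C)CCO[Si](c1ccccc1)(c1ccccc1)C(C)(C)C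
F8 | step 9 | α-allyloxycarbonyl analogue of lactone 13 | COC(=O)C(C)(C)/C=C/[C@@H]1OC(=O)C(C(=O)OCC=C)=C(CC[C@@H](C)CCO[Si](c2ccccc2)(c2ccccc2)C(C)(C)C)[C@@H]1C
F9 | step 9 | α-allyloxycarbonyl analogue of lactone 14 (C10 epimers) | COC(=O)C(C)(C)/C=C/[C@@H]1OC(=O)C(C(=O)OCC=C)[C@](C)(CC[C@@H](C)CCO[Si](c2ccccc2)(c2ccccc2)C(C)(C)C)[C@@H]1C
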